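**Retrosynthetic overview**

1. Last bonds: O–Si cleavage; C2–Ph with the 2S centre by Rh‑catalysed asymmetric 1,4‑addition of phenylboronic acid to chromone 14; the (Z)‑C8 side chain by Sonogashira coupling of 8‑iodochromone 8 with (R)‑alkynol acetate 12 (from (R)‑2‑methylglycidol) and Lindlar semihydrogenation.
2. The pyran‑4‑one ring is not closed at ring size six. It comes from the furan‑3‑one ring of 6‑hydroxybenzofuran‑3(2H)‑one 1 by insertion of one carbon (C3) between C2 and C4: zinc‑carbenoid cyclopropanation of the bis‑silyl enol ether 2, then iron(III) fragmentation, which also delivers the C2=C3 enone needed for the arylation.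
3. Enabling feature: in the heterocycle, C3 is the only ring atom bound neither to oxygen nor to the arene. The other five atoms O1–C2–C4(=O)–C4a–C8a are exactly the ring of a benzofuran‑3(2H)‑one. Its enol is a benzofuran with an olefin‑like, doubly oxygenated C2=C3 bond, and O1 on C2 stabilises the radical/cation that steers cleavage to the internal cyclopropane bond.
4. Ring order: benzene and furanone rings are present in 1; cyclopropane (transient) and pyranone (ring enlargement) both in step 2; no ring is formed afterwards.

Key step: step 2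

Assumption: the hydroxorhodium/(S)‑bisphosphine catalyst is taken to add phenyl to the chromone with the same facial sense as to cyclic enones ((S)‑ligand gives (S)‑3‑arylcyclohexanone), which corresponds to 2S here; if the sense proves opposite, the (R)‑ligand is used.

**Route**

Step 1
Reactants: 1 6-hydroxy-1-benzofuran-3(2H)-one
Product: 2 3,6-bis[(trimethylsilyl)oxy]-1-benzofuran
Conditions: TMSOTf (2.2 equiv), Et3N (3 equiv), CH2Cl2, 0 °C to rt; pentane extraction, no aqueous work-up
Reagents that add atoms: trimethylsilyl trifluoromethanesulfonate, C[Si](C)(C)OS(=O)(=O)C(F)(F)F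
Why: Silyl triflate/amine silylation of the phenol and O‑silylation of the easily enolised α‑aryloxy ketone, driven by formation of the benzofuran, should give the bis(silyl ether) in one operation (silyl enol ether formation).

Step 2
Reactants: 2 3,6-bis[(trimethylsilyl)oxy]-1-benzofuran
Product: 6 7-hydroxy-4H-chromen-4-one, via siloxycyclopropane 3 (not isolated), via 2-chlorochromanone 4 (not isolated), via chromone silyl ether 5 (not isolated)
Conditions: Et2Zn, CH2I2, CH2Cl2, 0 °C to rt; pyridine, filter, concentrate; FeCl3 (3 equiv), DMF, 0 °C to rt; NaOAc, MeOH, reflux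
Reagents that add atoms: diiodomethane, ICI
Why: The Furukawa‑type Simmons–Smith zinc carbenoid adds CH2 to the C2=C3 bond of 2, an electron‑rich 1,2‑dioxygenated enol‑ether double bond in a weakly aromatic furan ring, to give the cis‑fused siloxycyclopropane 3 by concerted [2+1] addition (the three‑membered ring is closed in one step on one face, the only fusion possible). Iron(III) chloride then turns the cyclopropyl silyl ether into an iron(III) alkoxide that fragments by homolysis and β‑scission of the internal C1a–C6b bond, so the six‑membered ring is not closed by a new bond but arises by opening the zero‑atom bridge of the 2‑oxabicyclo[3.1.0]hexane; the C2 radical is chlorinated (or oxidised to the oxocarbenium ion) to 4, acetate removes HCl to give the chromone, and methanol takes off the aryl silyl group. The closest known reaction is the iron(III) chloride ring enlargement of 1‑siloxybicyclo[n.1.0]alkanes, made by Simmons–Smith cyclopropanation of cycloalkanone silyl enol ethers, to cycloalk‑2‑enones. No stereocentre has to be controlled, since the two centres of racemic 3 and C2 of 4 disappear in the elimination. The selectivity needed is cleavage of the internal rather than the external cyclopropane bond; it is secured by O1 on C1a, which makes the ring‑enlarged radical a stabilised secondary α‑alkoxy radical whereas the alternative is a primary alkyl radical, and the carbenoid's preference for C2=C3 over the benzene ring follows from the two oxygen donors on that bond.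

Step 3
Reactants: 6 7-hydroxy-4H-chromen-4-one
Product: 7 7-hydroxy-8-iodo-4H-chromen-4-one
Conditions: NIS (1.05 equiv), TFA (cat.), MeCN, 0 °C to rt
Reagents that add atoms: N-iodosuccinimide, O=C1CCC(=O)N1I
Why: Electrophilic aromatic iodination ortho to the free phenol; in 7‑hydroxybenzopyran‑4‑ones the phenol reacts through its C7=C8 enol (bond fixation by the pyranone, as in 7‑hydroxycoumarins and 7‑hydroxyisoflavones), so C8 between the two oxygens is expected to be substituted in preference to C6.

Step 4
Reactants: 7 7-hydroxy-8-iodo-4H-chromen-4-one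
Product: 8 7-{[tert-butyl(dimethyl)silyl]oxy}-8-iodo-4H-chromen-4-one
Conditions: TBSCl, imidazole, DMF, rt
Reagents that add atoms: tert-butyldimethylsilyl chloride, CC(C)(C)[Si](C)(C)Cl
Why: Silyl ether formation masks the acidic phenol, which would otherwise cyclise onto the alkyne (furan formation) in the Sonogashira step and bind rhodium in step 9.

Step 5
Reactants: 9 [(2R)-2-methyloxiran-2-yl]methanol
Product: 11 (2R)-2-ethynyl-2-methyloxirane, via epoxy aldehyde 10 (not isolated)
Conditions: PhI(OAc)2 (1.1 equiv), TEMPO (10 mol %), CH2Cl2, rt; then MeOH, K2CO3, dimethyl (1-diazo-2-oxopropyl)phosphonate, 0 °C to rt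
Reagents that add atoms: dimethyl (1-diazo-2-oxopropyl)phosphonate, CC(=O)C(=[N+]=[N-])P(=O)(OC)OC
Why: TEMPO/iodine(III) oxidation stops at the aldehyde and the Ohira–Bestmann (Seyferth–Gilbert) homologation converts it into the terminal alkyne; the stereocentre is quaternary and cannot epimerise, so the configuration of 9 is carried over (the descriptor of 10 changes only through CIP priorities).

Step 6
Reactants: 11 (2R)-2-ethynyl-2-methyloxirane
Product: 12 (2R)-2-hydroxy-2-methylbut-3-yn-1-yl acetate
Conditions: CsOAc (0.5 equiv), AcOH (3 equiv), DMF, 60 °C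
Reagents that add atoms: acetic acid, CC(=O)O
Why: SN2 opening of the 2,2‑disubstituted epoxide by acetate at the unsubstituted CH2 terminus under buffered, non‑ionising conditions should give the tertiary alcohol/primary acetate directly and leaves the C–O bond at the quaternary stereocentre untouched.

Step 7
Reactants: 8 7-{[tert-butyl(dimethyl)silyl]oxy}-8-iodo-4H-chromen-4-one, 12 (2R)-2-hydroxy-2-methylbut-3-yn-1-yl acetate
Product: 13 (2R)-4-(7-{[tert-butyl(dimethyl)silyl]oxy}-4-oxo-4H-chromen-8-yl)-2-hydroxy-2-methylbut-3-yn-1-yl acetate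
Conditions: Pd(PPh3)2Cl2 (3 mol %), CuI (5 mol %), Et3N, THF (degassed), rt to 40 °C
Reagents that add atoms: none
Why: Sonogashira coupling of the electron‑poor, di‑ortho‑substituted aryl iodide with the terminal alkyne; a tertiary amine is used because secondary amines add to C2 of chromones.

Step 8
Reactants: 13 (2R)-4-(7-{[tert-butyl(dimethyl)silyl]oxy}-4-oxo-4H-chromen-8-yl)-2-hydroxy-2-methylbut-3-yn-1-yl acetate
Product: 14 (2R,3Z)-4-(7-{[tert-butyl(dimethyl)silyl]oxy}-4-oxo-4H-chromen-8-yl)-2-hydroxy-2-methylbut-3-en-1-yl acetate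
Conditions: H2 (1 atm), Lindlar catalyst (Pd/CaCO3, Pb), quinoline, EtOAc, rt
Reagents that add atoms: none
Why: Lindlar semihydrogenation, in which syn delivery of H2 on the poisoned palladium surface sets the Z double bond; the chromone C2=C3 bond (a vinylogous ester) should not be reduced.

Step 9
Reactants: 14 (2R,3Z)-4-(7-{[tert-butyl(dimethyl)silyl]oxy}-4-oxo-4H-chromen-8-yl)-2-hydroxy-2-methylbut-3-en-1-yl acetate, 15 phenylboronic acid
Product: 16 (2R,3Z)-4-[(2S)-7-{[tert-butyl(dimethyl)silyl]oxy}-4-oxo-2-phenyl-3,4-dihydro-2H-chromen-8-yl]-2-hydroxy-2-methylbut-3-en-1-yl acetate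
Conditions: [Rh(OH){(S)-MeO-F12-BIPHEP}]2 (3 mol % Rh), PhB(OH)2 (2.5 equiv), dioxane/H2O (10:1), 30 °C
Reagents that add atoms: none
Why: Hayashi–Miyaura asymmetric conjugate addition, in which the phenylrhodium species carbometallates the chromone enone and the chiral bisphosphine sets C2 as S (catalyst control, remote from the carbinol centre); the base‑free hydroxorhodium conditions avoid ring opening of the flavanone, and the unactivated Z‑alkene is not a partner for arylrhodium.

Step 10
Reactants: 16 (2R,3Z)-4-[(2S)-7-{[tert-butyl(dimethyl)silyl]oxy}-4-oxo-2-phenyl-3,4-dihydro-2H-chromen-8-yl]-2-hydroxy-2-methylbut-3-en-1-yl acetate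
Product: 17 (2R,3Z)-2-hydroxy-4-[(2S)-7-hydroxy-4-oxo-2-phenyl-3,4-dihydro-2H-chromen-8-yl]-2-methylbut-3-en-1-yl acetate
Conditions: TBAF, AcOH (1:1), THF, 0 °C
Reagents that add atoms: none
Why: Fluoride cleavage of the aryl silyl ether, buffered with acetic acid so that the primary acetate, the base‑labile flavanone C2 (retro‑oxa‑Michael) and the acid‑labile tertiary allylic alcohol should all survive.

**Compound list**

1 | 6-hydroxy-1-benzofuran-3(2H)-one | O=C1COc2cc(O)ccc12 | starting material
2 | 3,6-bis[(trimethylsilyl)oxy]-1-benzofuran | C[Si](C)(C)Oc1ccc2c(c1)occ2O[Si](C)(C)C | intermediate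
3 | rac-4,6b-bis[(trimethylsilyl)oxy]-1a,6b-dihydro-1H-cyclopropa[b][1]benzofuran (cis-fused) | C[Si](C)(C)Oc1ccc2c(c1)OC1CC21O[Si](C)(C)C | intermediate
4 | rac-2-chloro-7-[(trimethylsilyl)oxy]-2,3-dihydro-4H-chromen-4-one | C[Si](C)(C)Oc1ccc2c(c1)OC(Cl)CC2=O | intermediate
5 | 7-[(trimethylsilyl)oxy]-4H-chromen-4-one | C[Si](C)(C)Oc1ccc2c(c1)occc2=O | intermediate
6 | 7-hydroxy-4H-chromen-4-one | O=c1ccoc2cc(O)ccc12 | intermediate
7 | 7-hydroxy-8-iodo-4H-chromen-4-one | O=c1ccoc2c(I)c(O)ccc12 | intermediate
8 | 7-{[tert-butyl(dimethyl)silyl]oxy}-8-iodo-4H-chromen-4-one | CC(C)(C)[Si](C)(C)Oc1ccc2c(c1I)occc2=O | intermediate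
9 | [(2R)-2-methyloxiran-2-yl]methanol ((R)-2-methylglycidol) | C[C@]1(CO1)CO | starting material
10 | (2S)-2-methyloxirane-2-carbaldehyde | C[C@]1(CO1)C=O | intermediate
11 | (2R)-2-ethynyl-2-methyloxirane | C[C@]1(CO1)C#C | intermediate
12 | (2R)-2-hydroxy-2-methylbut-3-yn-1-yl acetate | CC(=O)OC[C@](C)(O)C#C | intermediate
13 | (2R)-4-(7-{[tert-butyl(dimethyl)silyl]oxy}-4-oxo-4H-chromen-8-yl)-2-hydroxy-2-methylbut-3-yn-1-yl acetate | CC(=O)OC[C@](C)(O)C#Cc1c(O[Si](C)(C)C(C)(C)C)ccc2c1occc2=O | intermediate
14 | (2R,3Z)-4-(7-{[tert-butyl(dimethyl)silyl]oxy}-4-oxo-4H-chromen-8-yl)-2-hydroxy-2-methylbut-3-en-1-yl acetate | CC(=O)OC[C@](C)(O)/C=C\c1c(O[Si](C)(C)C(C)(C)C)ccc2c1occc2=O | intermediate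
15 | phenylboronic acid | OB(O)c1ccccc1 | starting material
16 | (2R,3Z)-4-[(2S)-7-{[tert-butyl(dimethyl)silyl]oxy}-4-oxo-2-phenyl-3,4-dihydro-2H-chromen-8-yl]-2-hydroxy-2-methylbut-3-en-1-yl acetate | CC(=O)OC[C@](C)(O)/C=C\c1c(O[Si](C)(C)C(C)(C)C)ccc2c1O[C@H](c1ccccc1)CC2=O | intermediate
17 | (2R,3Z)-2-hydroxy-4-[(2S)-7-hydroxy-4-oxo-2-phenyl-3,4-dihydro-2H-chromen-8-yl]-2-methylbut-3-en-1-yl acetate | CC(=O)OC[C@](C)(O)/C=C\c1c(O)ccc2c1O[C@H](c1ccccc1)CC2=O | target

**Step count and risks**

Total step count: 10. Longest linear sequence: 8 (steps 1, 2, 3, 4, 7, 8, 9, 10).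

Steps most likely to fail:

Step 2. The zinc carbenoid may add only slowly to the heteroaromatic enol ether, and the iron(III) stage may desilylate without fragmentation or cut the external cyclopropane bond, which would return the five‑membered ketone or its 2‑methyl derivative instead of the enlarged ring. The fallback sets out from 2 and uses a free dihalocarbene, a stronger electrophile of the Ciamician–Dennstedt type that adds to benzofuran 2,3‑bonds and to silyl enol ethers. With CHBr3 and KOt‑Bu in pentane at −20 °C the gem‑dibromocyclopropane is expected to open spontaneously (cyclopropyl‑to‑allyl ionisation with loss of bromotrimethylsilane), giving after aqueous work‑up 3-bromo-7-hydroxy-4H-chromen-4-one F1. Palladium‑catalysed formate reduction (Pd(PPh3)4, HCO2H/Et3N, DMF, 60 °C) then removes the bromine and the route is rejoined at 6.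

Step 9. On the fully elaborated chromone the arylrhodium species may be held back by the free carbinol and the neighbouring Z‑styrene, so that conversion stalls, facial selectivity erodes or the alkene isomerises. The fallback moves the arylation in front of the side‑chain construction. It sets out from 8, which with 15 under the conditions of step 9 should give (2S)-7-{[tert-butyl(dimethyl)silyl]oxy}-8-iodo-2-phenyl-2,3-dihydro-4H-chromen-4-one F2 (the hindered aryl iodide is not expected to add oxidatively to the phosphine–rhodium(I) catalyst at 30 °C). Sonogashira coupling of F2 with 12 (Pd(PPh3)2Cl2, CuI, Et3N, rt) would give (2R)-4-[(2S)-7-{[tert-butyl(dimethyl)silyl]oxy}-4-oxo-2-phenyl-3,4-dihydro-2H-chromen-8-yl]-2-hydroxy-2-methylbut-3-yn-1-yl acetate F3, and Lindlar semihydrogenation of F3 rejoins the route at 16.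

Step 8. Hydrogen uptake at the di‑ortho‑substituted aryl alkyne may be slow, and forcing it risks over‑reduction to the saturated chain or Z‑to‑E isomerisation on the catalyst. The fallback builds the Z double bond before the aryl–carbon bond. It sets out from 12, which by rhodium‑catalysed trans‑hydroboration ([Rh(cod)Cl]2, P(i‑Pr)3, Et3N, pinacolborane, cyclohexane, rt) should give (2R,3Z)-2-hydroxy-2-methyl-4-(4,4,5,5-tetramethyl-1,3,2-dioxaborolan-2-yl)but-3-en-1-yl acetate F4. Suzuki–Miyaura coupling of F4 with 8 (Pd(dppf)Cl2, K3PO4, THF/H2O, 40 °C) proceeds with retention of alkene geometry and rejoins the route at 14.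

**Further compounds**

F1 | step 2 | 3-bromo-7-hydroxy-4H-chromen-4-one | O=c1c(Br)coc2cc(O)ccc12
F2 | step 9 | (2S)-7-{[tert-butyl(dimethyl)silyl]oxy}-8-iodo-2-phenyl-2,3-dihydro-4H-chromen-4-one | CC(C)(C)[Si](C)(C)Oc1ccc2c(c1I)O[C@H](c1ccccc1)CC2=O
F3 | step 9 | (2R)-4-[(2S)-7-{[tert-butyl(dimethyl)silyl]oxy}-4-oxo-2-phenyl-3,4-dihydro-2H-chromen-8-yl]-2-hydroxy-2-methylbut-3-yn-1-yl acetate | CC(=O)OC[C@](C)(O)C#Cc1c(O[Si](C)(C)C(C)(C)C)ccc2c1O[C@H](c1ccccc1)CC2=O
F4 | step 8 | (2R,3Z)-2-hydroxy-2-methyl-4-(4,4,5,5-tetramethyl-1,3,2-dioxaborolan-2-yl)but-3-en-1-yl acetate | CC(=O)OC[C@](C)(O)/C=C\B1OC(C)(C)C(C)(C)O1
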